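Early on the target climbs fast, so what you watch is how soon that climb gives way to the fall.

| setting | east | south | south-east | flask |
|---|---|---|---|---|
| starting material | 20 mM | 20 mM | 10 mM | 20 mM |
| partner | 22 mM | 22 mM | 22 mM | 22.0 mM |
| protic impurity | 1 mM | 4 mM | 2 mM | 2.00 mM |
| remark | run made earlier | run made earlier | run made earlier |  |
| time |  |  |  | 5.0 d |

- east (time / d: target / %, starting material / %): 0.0556: 7.5, 9.6; 0.125: 12.8, 4.9; 0.333: 13.1, 2.3; 0.833: 9.1, 1.9; 2.08: 1.5, 0; 5.00: 0, 0
- south (time / d: target / %, starting material / %): 0.0556: 6.1, 7.0; 0.125: 12.0, 5.2; 0.333: 11.5, 3.8; 0.833: 5.5, 0; 2.08: 0, 0; 5.00: 0, 1.7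
- south-east (time / d: target / %, starting material / %): 0.0556: 8.3, 5.2; 0.167: 14.3, 5.3; 0.500: 11.1, 3.1; 1.67: 2.0, 0; 5.00: 0.7, 0.3

(standard deviation of a reading: 1 percentage point)

- the moment within 5.0 d at which there is most target
- the amount of target, in percent of the starting material charged, at that time
- earliest time at which at least nineteen twentieths of that best amount are there, in d
- latest time at which they still are, in d

1. In the east run the target shows 7.5% at the first reading. Between 0.125 d and 0.333 d it gains 0.3 percentage points, which is less than the scatter of 1 point. So by then, within the scatter, the east readings show no net climb.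

2. Past that top, the east run drops from 13.1% to 1.5%. Call the time in which target halves there the fall half-life (an apparent first-order half-life): 0.559 d. This is a reading. The south-east run gives 0.473 d, but I take east, whose charge of starting material equals the flask's, though its protic impurity is lower.

3. Turn the question round. For the flask to keep half its top at 5.0 d, counting from 0.333 d as in the east run, the fall half-life would have to reach 4.67 d, which is 8.35 times the reading. Taking the east top and the fall half-life over unchanged, my own reckoning for the flask at 5.0 d is about 0.0400% of target.

4. The forecast gives 13.2% at 0.21 d, with a window from 0.125 d to 0.32 d, since the flask “should sit between east and south”.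

5. The flask gives 14.0% at 0.212 d, with the window from 0.145 d to 0.310 d, so it opens later than forecast.

    starting material ⇌ open intermediate (K = 12.0, k = 2.40 /h)
    partner → second intermediate (k = 0.420 /h)
    open intermediate + second intermediate ⇌ target (K = 18.0 /M, k = 34.0 /M/h)
    2 open intermediate → homo product (k = 0.470 /M/h)
    starting material + protic impurity → quenched substrate (k = 340 /M/h)
    open intermediate → decomposed reagent (k = 0.0780 /h)

6. At its best time the flask holds 46.8% of open intermediate beside 4.02% of starting material. Counting fall half-lives from the flask's best amount of target gives 0.0370% of target at 5.00 d, and the flask holds 0.0375% of target. For the same flask read at 30 h, the fall half-life gives 3.85% of target, and that flask holds 4.17%.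

The runs are simulated from invented constants, and the scatter is random.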